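**Retrosynthetic overview**

1. Agastenol is cut at the C7 ester (4-hydroxybenzoic acid) and then at O1–C5 of the oxolane (ring A: O1, C2, C3, C4, C5), which leaves an open-chain 1,4-diol.
2. The feature used: in ring A the C3–C4 unit lies between the aryl carbinol carbon C2 and, through the exocyclic double bond on C4, the benzylidene carbon C6 (aryl, H). The array C2(O)–C3–C4=C6 is the transposed-allyl pattern of an aldehyde allylboration, so C2–C3 comes from the allylboration and C4–C6 from the 1,2-metallate shift that first builds the α-aryl allylboronate.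
3. Three fragments meet in one flask: the lithiated N,N-diisopropylcarbamate of O-silylated vanillyl alcohol (C6), a (Z)-alkenyl pinacol boronate carrying C5–OTES and C7–OTBS (C3, C4, C5, C7; from propargyl alcohol through an ynoate), and O-silylated vanillin (C2).
4. Ring order: the key step closes no ring. Ring A, the only ring built, is closed afterwards by SN2 attack of O1 on activated C5; C7–O is then freed and acylated, and the phenols are unmasked.
5. Protecting groups: TIPS on both vanillyl phenols (stable to s-BuLi, alkoxide and mild acid), TES on C5–O (removed first), TBS on C7–O (removed second).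

Key step: step 9

Assumption: the enantiomer of the bis(oxazoline) ligand is chosen so that the equilibrated benzylic lithium compound is (S), and its borylation by the pinacol boronate is taken to go with retention; if the borylation goes with inversion, that choice is reversed and nothing else changes.

**Route**

Step 1
Reactants: 1 vanillin
Product: 2 3-methoxy-4-(triisopropylsilyloxy)benzaldehyde
Conditions: TIPSCl, imidazole, DMF, rt
Reagents that add atoms: triisopropylsilyl chloride, CC(C)[Si](Cl)(C(C)C)C(C)C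
Why: Imidazole-promoted silylation of the phenol; TIPS is chosen because it withstands s-BuLi, alkoxide and mild acid later, and 2 serves both as the aldehyde of step 9 and as the source of the carbamate.

Step 2
Reactants: 2 3-methoxy-4-(triisopropylsilyloxy)benzaldehyde
Product: 3 [3-methoxy-4-(triisopropylsilyloxy)phenyl]methanol
Conditions: NaBH4, MeOH, 0 °C
Reagents that add atoms: none
Why: Borohydride reduction of an aromatic aldehyde, to which the aryl TIPS ether is inert at 0 °C.

Step 3
Reactants: 3 [3-methoxy-4-(triisopropylsilyloxy)phenyl]methanol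
Product: 4 3-methoxy-4-(triisopropylsilyloxy)benzyl N,N-diisopropylcarbamate
Conditions: i-Pr2NCOCl, Et3N, CH2Cl2, reflux
Reagents that add atoms: N,N-diisopropylcarbamoyl chloride, CC(C)N(C(C)C)C(=O)Cl
Why: O-Carbamoylation of a primary benzylic alcohol gives the carbamate that later directs α-lithiation and acts as the leaving group of the 1,2-shift.

Step 4
Reactants: 5 propargyl alcohol
Product: 6 triethyl(prop-2-yn-1-yloxy)silane
Conditions: TESCl, imidazole, CH2Cl2, 0 °C
Reagents that add atoms: chlorotriethylsilane, CC[Si](Cl)(CC)CC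
Why: Standard silylation; TES is placed on the oxygen that ends on C5 because that ether must be removed before the TBS ether on C7.

Step 5
Reactants: 6 triethyl(prop-2-yn-1-yloxy)silane
Product: 8 methyl 4-(triethylsilyloxy)but-2-ynoate, via lithium acetylide 7 (not isolated)
Conditions: n-BuLi, THF, −78 °C; ClCO2Me, −78 → 0 °C
Reagents that add atoms: methyl chloroformate, COC(=O)Cl
Why: Deprotonation of the terminal alkyne and C-acylation of the lithium acetylide with the chloroformate.

Step 6
Reactants: 8 methyl 4-(triethylsilyloxy)but-2-ynoate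
Product: 9 methyl (Z)-3-(4,4,5,5-tetramethyl-1,3,2-dioxaborolan-2-yl)-4-(triethylsilyloxy)but-2-enoate
Conditions: B2pin2, CuCl (cat.), NaOt-Bu (cat.), Xantphos (cat.), MeOH (2 equiv), THF, rt
Reagents that add atoms: bis(pinacolato)diboron, CC1(C)OB(OC1(C)C)B1OC(C)(C)C(C)(C)O1
Why: Copper-catalysed conjugate borylation of an ynoate: the boryl copper species adds syn with boron at the β-carbon and methanol protonates the α-carbon, so boron and the vinylic hydrogen are cis (Z isomer).

Step 7
Reactants: 9 methyl (Z)-3-(4,4,5,5-tetramethyl-1,3,2-dioxaborolan-2-yl)-4-(triethylsilyloxy)but-2-enoate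
Product: 10 (Z)-3-(4,4,5,5-tetramethyl-1,3,2-dioxaborolan-2-yl)-4-(triethylsilyloxy)but-2-en-1-ol
Conditions: i-Bu2AlH, CH2Cl2, −78 °C; aq potassium sodium tartrate
Reagents that add atoms: none
Why: 1,2-Reduction of the enoate ester to the allylic alcohol at low temperature leaves the pinacol boronate, the TES ether and the alkene geometry untouched, and boron is trans to the new CH2OH so no oxaborole can form.

Step 8
Reactants: 10 (Z)-3-(4,4,5,5-tetramethyl-1,3,2-dioxaborolan-2-yl)-4-(triethylsilyloxy)but-2-en-1-ol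
Product: 11 2-[(2Z)-4-(tert-butyldimethylsilyloxy)-1-(triethylsilyloxy)but-2-en-2-yl]-4,4,5,5-tetramethyl-1,3,2-dioxaborolane (boron cis to the vinylic H and trans to CH2OTBS)
Conditions: TBSCl, imidazole, CH2Cl2, 0 °C → rt
Reagents that add atoms: tert-butyldimethylsilyl chloride, CC(C)(C)[Si](C)(C)Cl
Why: Standard silylation of the primary allylic alcohol gives the differentiated bis-silyl ether.

Step 9
Reactants: 4 3-methoxy-4-(triisopropylsilyloxy)benzyl N,N-diisopropylcarbamate; 11 the (Z)-alkenyl pinacol boronate; 2 3-methoxy-4-(triisopropylsilyloxy)benzaldehyde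
Product: 16 anti homoallylic alcohol (1R,2S,3E)-2-[(tert-butyldimethylsilyloxy)methyl]-1,4-bis[3-methoxy-4-(triisopropylsilyloxy)phenyl]-3-[(triethylsilyloxy)methyl]but-3-en-1-ol, via lithiated carbamate 12 (not isolated), via boronate complex 13 (not isolated), via allylboronate 14 (not isolated), via borate ester 15 (not isolated)
Conditions: 4, s-BuLi, chiral 2,2'-(pentane-3,3-diyl)bis[4-isopropyl-4,5-dihydrooxazole] (the enantiomer that gives (S)-12), toluene, −78 °C, 2 h; 11, −78 °C, 1 h, then → rt; 2, rt, 16 h; H2O work-up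
Reagents that add atoms: none
Why: s-BuLi with the bis(oxazoline) removes a benzylic proton next to the carbamate oxygen of 4, the two diastereomeric lithium complexes equilibrate to the (S)-compound 12 (dynamic thermodynamic resolution), and 12 adds to the boron of 11 with retention to give ate complex 13. On warming, the alkenyl group shifts from boron to C6 anti to the departing carbamate (1,2-metallate rearrangement, inversion at C6), which forms C4–C6 and the (R)-α-aryl allylboronate 14; this is the known lithiation–borylation of a carbamate with an alkenyl pinacol boronate. 14 then adds aldehyde 2 through a closed six-membered chair with the carbonyl oxygen on boron (allylboration), forming C2–C3 and moving the double bond to C4=C6; the chair is a transition state only and no ring of the target is closed. In the chair the aryl of 2 is equatorial, the CH2OTBS group is equatorial because it is trans to C6 in 14 (hence anti C2/C3), and the C6 aryl is axial to avoid A(1,2) strain with the CH2OTES group on C4 and contact with the pinacol methyls, so it ends cis to C3 (E alkene). With these three preferences the (R) centre at C6 fixes both the aldehyde face and the allyl face, giving (1R,2S) in 16 (2R,3S in target numbering), and is itself consumed. The step needs benzylic rather than ring lithiation (secured by lithium complexation to the carbamate), carbon rather than oxygen migration (the sp2 carbon migrates readily onto a benzylic carbon with a good leaving group), and capture of 14 before any 1,3-boron shift (pinacol esters shift slowly at rt).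

Step 10
Reactants: 16 the anti homoallylic alcohol
Product: 17 (2E,3S,4R)-3-[(tert-butyldimethylsilyloxy)methyl]-2-[3-methoxy-4-(triisopropylsilyloxy)benzylidene]-4-[3-methoxy-4-(triisopropylsilyloxy)phenyl]butane-1,4-diol
Conditions: PPTS (cat.), MeOH/CH2Cl2, 0 °C
Reagents that add atoms: none
Why: Acid-catalysed methanolysis removes the primary TES ether much faster than the primary TBS or the aryl TIPS ethers.

Step 11
Reactants: 17 the 1,4-diol
Product: 19 tert-butyl{[(2R,3S,4E)-4-[3-methoxy-4-(triisopropylsilyloxy)benzylidene]-2-[3-methoxy-4-(triisopropylsilyloxy)phenyl]oxolan-3-yl]methoxy}dimethylsilane, via allylic mesylate 18 (not isolated)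
Conditions: MsCl, 2,4,6-collidine, CH2Cl2, 0 °C; then t-BuOK, THF, −40 → 0 °C
Reagents that add atoms: none
Why: Selective sulfonylation of the unhindered primary allylic hydroxyl is followed by an intramolecular Williamson etherification in which the C2 alkoxide displaces the mesylate at C5 (5-exo-tet SN2), closing ring A without touching C2 or C3; the leaving group is in place before the alkoxide is made, which leaves little time for silyl migration.

Step 12
Reactants: 19 the silylated oxolane
Product: 20 [(2R,3S,4E)-4-[3-methoxy-4-(triisopropylsilyloxy)benzylidene]-2-[3-methoxy-4-(triisopropylsilyloxy)phenyl]oxolan-3-yl]methanol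
Conditions: CSA (cat.), MeOH/CH2Cl2, 0 °C
Reagents that add atoms: none
Why: Acid-catalysed methanolysis cleaves the primary alkyl TBS ether selectively, because aryl silyl ethers react much more slowly under acidic conditions.

Step 13
Reactants: 21 4-hydroxybenzoic acid
Product: 23 4-(tert-butyldimethylsilyloxy)benzoic acid, via silyl ester 22 (not isolated)
Conditions: TBSCl (2.2 equiv), imidazole, DMF, rt; then AcOH/THF/H2O, rt
Reagents that add atoms: tert-butyldimethylsilyl chloride, CC(C)(C)[Si](C)(C)Cl
Why: Both OH groups are silylated and the labile silyl ester is then hydrolysed selectively, leaving the aryl silyl ether.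

Step 14
Reactants: 20 the oxolane alcohol; 23 4-(tert-butyldimethylsilyloxy)benzoic acid
Product: 24 [(2R,3S,4E)-4-[3-methoxy-4-(triisopropylsilyloxy)benzylidene]-2-[3-methoxy-4-(triisopropylsilyloxy)phenyl]oxolan-3-yl]methyl 4-(tert-butyldimethylsilyloxy)benzoate
Conditions: DCC, DMAP (cat.), CH2Cl2, 0 °C → rt
Reagents that add atoms: none
Why: Steglich esterification (carbodiimide activation with DMAP acyl transfer) of the primary alcohol under neutral conditions.

Step 15
Reactants: 24 the tris-silylated ester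
Product: 25 agastenol, [(2R,3S,4E)-4-(4-hydroxy-3-methoxybenzylidene)-2-(4-hydroxy-3-methoxyphenyl)oxolan-3-yl]methyl 4-hydroxybenzoate
Conditions: TBAF, AcOH, THF, 0 °C
Reagents that add atoms: none
Why: Fluoride cleaves all three aryl silyl ethers, and the acetic acid buffer keeps the phenols protonated so that neither the benzoate ester nor the benzylic C2–O1 bond is endangered by phenoxide.

**Compound list**

1 | vanillin | COc1cc(C=O)ccc1O | starting material
2 | 3-methoxy-4-(triisopropylsilyloxy)benzaldehyde | COc1cc(C=O)ccc1O[Si](C(C)C)(C(C)C)C(C)C | intermediate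
3 | [3-methoxy-4-(triisopropylsilyloxy)phenyl]methanol | COc1cc(CO)ccc1O[Si](C(C)C)(C(C)C)C(C)C | intermediate
4 | 3-methoxy-4-(triisopropylsilyloxy)benzyl N,N-diisopropylcarbamate | COc1cc(COC(=O)N(C(C)C)C(C)C)ccc1O[Si](C(C)C)(C(C)C)C(C)C | intermediate
5 | propargyl alcohol | C#CCO | starting material
6 | triethyl(prop-2-yn-1-yloxy)silane | C#CCO[Si](CC)(CC)CC | intermediate
7 | lithium acetylide of 6 (not isolated) | [Li]C#CCO[Si](CC)(CC)CC | intermediate
8 | methyl 4-(triethylsilyloxy)but-2-ynoate | COC(=O)C#CCO[Si](CC)(CC)CC | intermediate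
9 | methyl (Z)-3-(pinacolboryl)-4-(triethylsilyloxy)but-2-enoate | COC(=O)/C=C(\CO[Si](CC)(CC)CC)B1OC(C)(C)C(C)(C)O1 | intermediate
10 | (Z)-3-(pinacolboryl)-4-(triethylsilyloxy)but-2-en-1-ol | OC/C=C(\CO[Si](CC)(CC)CC)B1OC(C)(C)C(C)(C)O1 | intermediate
11 | 2-[(2Z)-4-(tert-butyldimethylsilyloxy)-1-(triethylsilyloxy)but-2-en-2-yl]-4,4,5,5-tetramethyl-1,3,2-dioxaborolane | CC[Si](CC)(CC)OC/C(B1OC(C)(C)C(C)(C)O1)=C\CO[Si](C)(C)C(C)(C)C | intermediate
12 | (S)-α-lithio derivative of carbamate 4, as its bis(oxazoline) complex (not isolated) | [Li][C@H](OC(=O)N(C(C)C)C(C)C)c1ccc(O[Si](C(C)C)(C(C)C)C(C)C)c(OC)c1 | intermediate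
13 | lithium boronate (ate) complex, (S) at the benzylic carbon (not isolated) | [Li+].CC[Si](CC)(CC)OC/C(=C\CO[Si](C)(C)C(C)(C)C)[B-]1(OC(C)(C)C(C)(C)O1)[C@H](OC(=O)N(C(C)C)C(C)C)c1ccc(O[Si](C(C)C)(C(C)C)C(C)C)c(OC)c1 | intermediate
14 | (R)-α-aryl allylboronate, C7 trans to C6 on the C3=C4 bond (not isolated) | CC[Si](CC)(CC)OC/C(=C\CO[Si](C)(C)C(C)(C)C)[C@H](B1OC(C)(C)C(C)(C)O1)c1ccc(O[Si](C(C)C)(C(C)C)C(C)C)c(OC)c1 | intermediate
15 | O-pinacolboryl ether of 16 (not isolated) | COc1cc(/C=C(/CO[Si](CC)(CC)CC)[C@@H](CO[Si](C)(C)C(C)(C)C)[C@@H](OB2OC(C)(C)C(C)(C)O2)c2ccc(O[Si](C(C)C)(C(C)C)C(C)C)c(OC)c2)ccc1O[Si](C(C)C)(C(C)C)C(C)C | intermediate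
16 | (1R,2S,3E)-2-[(tert-butyldimethylsilyloxy)methyl]-1,4-bis[3-methoxy-4-(triisopropylsilyloxy)phenyl]-3-[(triethylsilyloxy)methyl]but-3-en-1-ol | COc1cc(/C=C(/CO[Si](CC)(CC)CC)[C@@H](CO[Si](C)(C)C(C)(C)C)[C@@H](O)c2ccc(O[Si](C(C)C)(C(C)C)C(C)C)c(OC)c2)ccc1O[Si](C(C)C)(C(C)C)C(C)C | intermediate
17 | (2E,3S,4R)-3-[(tert-butyldimethylsilyloxy)methyl]-2-[3-methoxy-4-(triisopropylsilyloxy)benzylidene]-4-[3-methoxy-4-(triisopropylsilyloxy)phenyl]butane-1,4-diol | COc1cc(/C=C(/CO)[C@@H](CO[Si](C)(C)C(C)(C)C)[C@@H](O)c2ccc(O[Si](C(C)C)(C(C)C)C(C)C)c(OC)c2)ccc1O[Si](C(C)C)(C(C)C)C(C)C | intermediate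
18 | primary allylic (C5) mesylate of 17 (not isolated) | COc1cc(/C=C(/COS(C)(=O)=O)[C@@H](CO[Si](C)(C)C(C)(C)C)[C@@H](O)c2ccc(O[Si](C(C)C)(C(C)C)C(C)C)c(OC)c2)ccc1O[Si](C(C)C)(C(C)C)C(C)C | intermediate
19 | tert-butyl{[(2R,3S,4E)-4-[3-methoxy-4-(triisopropylsilyloxy)benzylidene]-2-[3-methoxy-4-(triisopropylsilyloxy)phenyl]oxolan-3-yl]methoxy}dimethylsilane | COc1cc(/C=C2/CO[C@@H](c3ccc(O[Si](C(C)C)(C(C)C)C(C)C)c(OC)c3)[C@@H]2CO[Si](C)(C)C(C)(C)C)ccc1O[Si](C(C)C)(C(C)C)C(C)C | intermediate
20 | [(2R,3S,4E)-4-[3-methoxy-4-(triisopropylsilyloxy)benzylidene]-2-[3-methoxy-4-(triisopropylsilyloxy)phenyl]oxolan-3-yl]methanol | COc1cc(/C=C2/CO[C@@H](c3ccc(O[Si](C(C)C)(C(C)C)C(C)C)c(OC)c3)[C@@H]2CO)ccc1O[Si](C(C)C)(C(C)C)C(C)C | intermediate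
21 | 4-hydroxybenzoic acid | O=C(O)c1ccc(O)cc1 | starting material
22 | tert-butyldimethylsilyl 4-(tert-butyldimethylsilyloxy)benzoate (not isolated) | CC(C)(C)[Si](C)(C)OC(=O)c1ccc(O[Si](C)(C)C(C)(C)C)cc1 | intermediate
23 | 4-(tert-butyldimethylsilyloxy)benzoic acid | O=C(O)c1ccc(O[Si](C)(C)C(C)(C)C)cc1 | intermediate
24 | [(2R,3S,4E)-4-[3-methoxy-4-(triisopropylsilyloxy)benzylidene]-2-[3-methoxy-4-(triisopropylsilyloxy)phenyl]oxolan-3-yl]methyl 4-(tert-butyldimethylsilyloxy)benzoate | COc1cc(/C=C2/CO[C@@H](c3ccc(O[Si](C(C)C)(C(C)C)C(C)C)c(OC)c3)[C@@H]2COC(=O)c2ccc(O[Si](C)(C)C(C)(C)C)cc2)ccc1O[Si](C(C)C)(C(C)C)C(C)C | intermediate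
25 | agastenol | COc1cc(/C=C2/CO[C@@H](c3ccc(O)c(OC)c3)[C@@H]2COC(=O)c2ccc(O)cc2)ccc1O | target

**Step count**

Total: 15 steps. Longest linear sequence: 11 steps (propargyl alcohol through steps 4, 5, 6, 7, 8, 9, 10, 11, 12, 14, 15).

**Steps most likely to fail**

Step 9. The lithiated primary benzylic carbamate may epimerise or resolve incompletely, and the electron-rich benzylic ate complex may partly ionise during the shift; both would lower the enantiomeric purity. The crowded allylboronate may also add only slowly to the electron-rich aldehyde.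
Fallback: an auxiliary-controlled aldol and lactone route that sets out from aldehyde 2 and returns at diol 17, bypassing steps 9 and 10. (R)-4-Benzyl-1,3-oxazolidin-2-one is N-acylated (n-BuLi, methyl 4-chloro-4-oxobutanoate) to the succinate imide F1. Its dibutylboron enolate (Bu2BOTf, i-Pr2NEt, CH2Cl2, −78 °C) adds to 2 in an Evans syn aldol reaction to give the syn aldol adduct F2. F2 lactonises onto the methyl ester (PPTS cat., warming) to the trans lactone imide F3. NaBH4 in THF/H2O removes the auxiliary reductively to give the hydroxymethyl lactone F4, which is silylated (TBSCl, imidazole) to the lactone silyl ether F5. The lithium enolate of F5 (LiN(SiMe3)2, THF, −78 °C) adds to a second portion of 2 to give the aldol adduct F6. Dehydration (MsCl, Et3N, then DBU) gives the (E)-benzylidene lactone F7, with the aryl anti to the carbonyl. Excess i-Bu2AlH (CH2Cl2, −78 → 0 °C) reduces the lactone to the allylic 1,4-diol 17. Here C2 and C3 are set by the auxiliary and the alkene geometry by thermodynamics.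

Step 11. The benzylic hydroxyl may be sulfonylated in competition, the cinnamyl-type mesylate may ionise and be attacked at C6 instead of C5, or the C7 silyl group may migrate to the C2 alkoxide.
Fallback: it sets out from diol 17 and returns at oxolane 19. The ring is closed at the other C–O bond by acid (CSA cat., CH2Cl2, −20 → 0 °C): the p-silyloxybenzylic hydroxyl at C2 ionises and the C5 hydroxyl captures the cation. This is the dehydrative cyclisation long used for 2-aryl-oxolane lignans, and it should favour the 2,3-trans isomer because the product equilibrates through the same cation. No new compound is made (F0).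

Step 12. Acid may open the doubly activated oxolane (O1–C2 benzylic, O1–C5 cinnamylic) or remove an aryl silyl ether before the alkyl TBS ether is gone.
Fallback: it sets out from oxolane 19 and returns at target 25, bypassing steps 12 to 15. All silyl groups are removed at once (TBAF, AcOH, THF) to give the triol F8. Its primary alcohol is then esterified with unprotected 4-hydroxybenzoic acid 21 under Mitsunobu conditions (PPh3, DIAD, THF, 0 °C). The carboxylic acid is far more acidic than the phenols and is the effective pronucleophile, and C7 carries no stereocentre.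

**Further compounds**

F1 | step 9 | (4R)-4-benzyl-3-(4-methoxy-4-oxobutanoyl)-1,3-oxazolidin-2-one | COC(=O)CCC(=O)N1[C@H](Cc2ccccc2)COC1=O
F2 | step 9 | methyl (3R,4R)-3-{[(4R)-4-benzyl-2-oxo-1,3-oxazolidin-3-yl]carbonyl}-4-hydroxy-4-[3-methoxy-4-(triisopropylsilyloxy)phenyl]butanoate | COC(=O)C[C@@H](C(=O)N1[C@H](Cc2ccccc2)COC1=O)[C@@H](O)c1ccc(O[Si](C(C)C)(C(C)C)C(C)C)c(OC)c1
F3 | step 9 | (4R)-4-benzyl-3-{[(2R,3R)-2-[3-methoxy-4-(triisopropylsilyloxy)phenyl]-5-oxooxolan-3-yl]carbonyl}-1,3-oxazolidin-2-one | O=C1C[C@@H](C(=O)N2[C@H](Cc3ccccc3)COC2=O)[C@H](c2ccc(O[Si](C(C)C)(C(C)C)C(C)C)c(OC)c2)O1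
F4 | step 9 | (4S,5R)-4-(hydroxymethyl)-5-[3-methoxy-4-(triisopropylsilyloxy)phenyl]oxolan-2-one | O=C1C[C@@H](CO)[C@H](c2ccc(O[Si](C(C)C)(C(C)C)C(C)C)c(OC)c2)O1
F5 | step 9 | (4S,5R)-4-[(tert-butyldimethylsilyloxy)methyl]-5-[3-methoxy-4-(triisopropylsilyloxy)phenyl]oxolan-2-one | O=C1C[C@@H](CO[Si](C)(C)C(C)(C)C)[C@H](c2ccc(O[Si](C(C)C)(C(C)C)C(C)C)c(OC)c2)O1
F6 | step 9 | (4S,5R)-4-[(tert-butyldimethylsilyloxy)methyl]-3-{hydroxy[3-methoxy-4-(triisopropylsilyloxy)phenyl]methyl}-5-[3-methoxy-4-(triisopropylsilyloxy)phenyl]oxolan-2-one (the two new centres unassigned) | COc1cc(C(O)C2C(=O)O[C@@H](c3ccc(O[Si](C(C)C)(C(C)C)C(C)C)c(OC)c3)[C@@H]2CO[Si](C)(C)C(C)(C)C)ccc1O[Si](C(C)C)(C(C)C)C(C)C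
F7 | step 9 | (3E,4S,5R)-4-[(tert-butyldimethylsilyloxy)methyl]-3-[3-methoxy-4-(triisopropylsilyloxy)benzylidene]-5-[3-methoxy-4-(triisopropylsilyloxy)phenyl]oxolan-2-one | COc1cc(/C=C2/C(=O)O[C@@H](c3ccc(O[Si](C(C)C)(C(C)C)C(C)C)c(OC)c3)[C@@H]2CO[Si](C)(C)C(C)(C)C)ccc1O[Si](C(C)C)(C(C)C)C(C)C
F0 | step 11 | none | none
F8 | step 12 | 4-[(2R,3S,4E)-4-(4-hydroxy-3-methoxybenzylidene)-3-(hydroxymethyl)oxolan-2-yl]-2-methoxyphenol | COc1cc(/C=C2/CO[C@@H](c3ccc(O)c(OC)c3)[C@@H]2CO)ccc1O
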